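**Retrosynthetic overview**

- The strategy rests on the para-hydroxyphenyl ring of 1-(4-hydroxyphenyl)octadecan-5-one. Its C–OH carbon is read as the carbonyl carbon of a cyclohex-2-enone, and the para carbon carrying chain C1 as enone C4. The chain C5 ketone, four methylenes from the ring, is masked as a dioxolane.
- The last two operations are aerobic dehydrogenation of the 4-alkylcyclohex-2-enone to the phenol, then ketal hydrolysis.
- The enone is the only carbocycle built (step 4). It is cut at ring C4–C5 (Michael) and ring C2=C3 (aldol condensation) into methyl vinyl ketone and 6-(2-tridecyl-1,3-dioxolan-2-yl)hexanal, whose α-CH2 becomes ring C4.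
- The aldehyde comes from methyl 7-oxoicosanoate by ketalisation and partial reduction. The keto ester comes from tridecylmagnesium bromide and methyl 7-chloro-7-oxoheptanoate.

Key step: step 4

Assumption: methyl 7-chloro-7-oxoheptanoate (the half-ester acid chloride of pimelic acid) is taken as a purchasable compound, and the transient ring stereocentre of the cyclohexenone is carried as the racemate because the target is achiral.

**Route**

Step 1
Reactants: 1 1-bromotridecane; 2 methyl 7-chloro-7-oxoheptanoate
Product: 4 methyl 7-oxoicosanoate, via tridecylmagnesium bromide 3 (not isolated)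
Conditions: Mg, THF, 50 °C; then added to 2, Fe(acac)3 (3 mol%), THF, −78 °C
Reagents that add atoms: none
Why: Grignard formation followed by iron-catalysed acylation of the alkylmagnesium halide by the acid chloride, which at −78 °C should be far faster than attack on the methyl ester or on the ketone formed, so that the keto ester is expected without tertiary alcohol.

Step 2
Reactants: 4 methyl 7-oxoicosanoate
Product: 5 methyl 6-(2-tridecyl-1,3-dioxolan-2-yl)hexanoate
Conditions: 1,2-bis(trimethylsilyloxy)ethane (1.5 equiv), TMSOTf (2 mol%), CH2Cl2, −78 to −20 °C; pyridine quench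
Reagents that add atoms: 1,2-bis(trimethylsilyloxy)ethane, C[Si](C)(C)OCCO[Si](C)(C)C
Why: Noyori ketalisation, in which the silyl triflate activates the unhindered ketone and formation of hexamethyldisiloxane drives dioxolane closure at low temperature, where the methyl ester should neither transesterify nor react.

Step 3
Reactants: 5 methyl 6-(2-tridecyl-1,3-dioxolan-2-yl)hexanoate
Product: 6 6-(2-tridecyl-1,3-dioxolan-2-yl)hexanal
Conditions: i-Bu2AlH (1.1 equiv), CH2Cl2, −78 °C; MeOH quench, aq. potassium sodium tartrate
Reagents that add atoms: none
Why: Partial reduction of an ester with i-Bu2AlH, in which the aluminium hemiacetal formed by one hydride transfer should persist at −78 °C until the quench and so release the aldehyde, the dioxolane being inert to the hydride.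

Step 4
Reactants: 6 6-(2-tridecyl-1,3-dioxolan-2-yl)hexanal; 7 methyl vinyl ketone (but-3-en-2-one)
Product: 11 4-[4-(2-tridecyl-1,3-dioxolan-2-yl)butyl]cyclohex-2-en-1-one (racemic), via diethyl enamine 8 (not isolated), via keto aldehyde 9 (not isolated), via aldol 10 (not isolated)
Conditions: 7 (1.5 equiv), Et2NSiMe3 (0.3 equiv), MeCN, reflux; concentrate; then aq. KOH (0.3 equiv), n-Bu4NOH (cat.), THF–Et2O, reflux
Reagents that add atoms: none
Why: The diethylamine delivered by the aminosilane condenses with the aldehyde to enamine 8, whose nucleophilic carbon (the former α-CH2 of 6) adds to the terminal vinyl carbon of 7, and hydrolysis of the adduct by the water of condensation returns the amine and leaves the 1,5-keto aldehyde 9 with the ring C4–C5 bond in place. Hydroxide then forms the methyl-side enolate of 9, which attacks the aldehyde carbon to give aldol 10, and E1cB loss of water installs the ring C2=C3 double bond of 11. The closest known reaction type is the amine-catalysed Michael addition of aldehydes to vinyl ketones followed by base-mediated aldol condensation, that is, the enamine variant of the Robinson annulation leading to 4-substituted cyclohex-2-enones. The six-membered ring closes in a 6-(enolendo)-exo-trig mode, since both enolate carbons lie inside the new ring and the aldehyde oxygen outside it. The ring C4 stereocentre arises without control and is racemic, which is immaterial because step 5 removes it, and the carbinol centre of 10 is lost on dehydration. The step needs the aldehyde to be the only enamine-forming carbonyl and the methyl ketone to be the only aldol donor that can reach a six-membered ring; the dioxolane on the chain ketone secures the first, the second follows because every other enolate–carbonyl pairing in 9 would close a four-membered ring, and the now tertiary α-carbon of 9 should resist a second Michael addition.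

Step 5
Reactants: 11 4-[4-(2-tridecyl-1,3-dioxolan-2-yl)butyl]cyclohex-2-en-1-one
Product: 13 4-[4-(2-tridecyl-1,3-dioxolan-2-yl)butyl]phenol, via cyclohexadienone 12 (not isolated)
Conditions: Pd(O2CCF3)2 (5 mol%), 2-(dimethylamino)pyridine (10 mol%), TsOH·H2O (20 mol%), O2 (1 atm), DMSO, 80 °C
Reagents that add atoms: none
Why: Aerobic palladium-catalysed dehydrogenation of a cyclohexenone, in which divalent palladium forms the C6 enolate, β-hydride elimination from C5 gives the cross-conjugated dienone 12 that tautomerises irreversibly to the phenol, and O2 reoxidises the zerovalent palladium with water as the only by-product; any dioxolane lost to the acid co-catalyst only anticipates step 6.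

Step 6
Reactants: 13 4-[4-(2-tridecyl-1,3-dioxolan-2-yl)butyl]phenol
Product: 14 1-(4-hydroxyphenyl)octadecan-5-one (target)
Conditions: 1 M HCl, THF, rt
Reagents that add atoms: water, O
Why: Acid-catalysed hydrolysis of the dioxolane (ketal deprotection) through the oxocarbenium ion and hemiketal, which should leave the phenol and the saturated dialkyl ketone untouched.

**Compound list**

1 | 1-bromotridecane | CCCCCCCCCCCCCBr | starting material
2 | methyl 7-chloro-7-oxoheptanoate | COC(=O)CCCCCC(Cl)=O | starting material
3 | tridecylmagnesium bromide | CCCCCCCCCCCCC[Mg]Br | intermediate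
4 | methyl 7-oxoicosanoate | CCCCCCCCCCCCCC(=O)CCCCCC(=O)OC | intermediate
5 | methyl 6-(2-tridecyl-1,3-dioxolan-2-yl)hexanoate | COC(=O)CCCCCC1(CCCCCCCCCCCCC)OCCO1 | intermediate
6 | 6-(2-tridecyl-1,3-dioxolan-2-yl)hexanal | O=CCCCCCC1(CCCCCCCCCCCCC)OCCO1 | intermediate
7 | methyl vinyl ketone (but-3-en-2-one) | CC(=O)C=C | starting material
8 | (E)-N,N-diethyl-6-(2-tridecyl-1,3-dioxolan-2-yl)hex-1-en-1-amine | CCN(CC)/C=C/CCCCC1(CCCCCCCCCCCCC)OCCO1 | intermediate
9 | 5-oxo-2-[4-(2-tridecyl-1,3-dioxolan-2-yl)butyl]hexanal (racemic) | O=CC(CCC(C)=O)CCCCC1(CCCCCCCCCCCCC)OCCO1 | intermediate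
10 | 3-hydroxy-4-[4-(2-tridecyl-1,3-dioxolan-2-yl)butyl]cyclohexan-1-one (racemic, mixture of diastereomers) | O=C1CC(O)C(CCCCC2(CCCCCCCCCCCCC)OCCO2)CC1 | intermediate
11 | 4-[4-(2-tridecyl-1,3-dioxolan-2-yl)butyl]cyclohex-2-en-1-one (racemic) | O=C1C=CC(CCCCC2(CCCCCCCCCCCCC)OCCO2)CC1 | intermediate
12 | 4-[4-(2-tridecyl-1,3-dioxolan-2-yl)butyl]cyclohexa-2,5-dien-1-one | O=C1C=CC(CCCCC2(CCCCCCCCCCCCC)OCCO2)C=C1 | intermediate
13 | 4-[4-(2-tridecyl-1,3-dioxolan-2-yl)butyl]phenol | Oc1ccc(CCCCC2(CCCCCCCCCCCCC)OCCO2)cc1 | intermediate
14 | 1-(4-hydroxyphenyl)octadecan-5-one | CCCCCCCCCCCCCC(=O)CCCCc1ccc(O)cc1 | target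

**Step count**

Total steps: 6. Longest linear sequence: 6 steps (from 1 or 2 to 14).

**Steps most likely to fail, with fallbacks**

Step 4. The aldehyde may condense with itself faster than its enamine adds to the enone, the vinyl ketone may oligomerise, or the aldol may stop short of dehydration. The fallback is a stepwise Stork sequence with a stoichiometric, pre-formed enamine, so that no free aldehyde meets enone or base. It sets out from 6, which is stirred with pyrrolidine and K2CO3 in Et2O, filtered and concentrated to 1-[(E)-6-(2-tridecyl-1,3-dioxolan-2-yl)hex-1-en-1-yl]pyrrolidine F1. F1 is treated with 7 in MeCN at room temperature and the adduct is hydrolysed with an aqueous AcOH–NaOAc buffer to the keto aldehyde 9, now isolated. Cyclisation of 9 with KOH in MeOH should then give the enone, so the fallback comes back to the route at 11.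

Step 5. Turnover may stall through aggregation of reduced palladium, and acid-promoted loss of the dioxolane may expose the chain ketone to oxidation at its α-positions. The fallback is a metal-free selenoxide elimination under basic and then buffered conditions, and it sets out from 11. Kinetic deprotonation at C6 with LiN(i-Pr)2 in THF at −78 °C and trapping with PhSeCl should give 6-(phenylselanyl)-4-[4-(2-tridecyl-1,3-dioxolan-2-yl)butyl]cyclohex-2-en-1-one F2. Oxidation with H2O2 and pyridine in CH2Cl2 at 0 °C should give the selenoxide 6-(benzeneseleninyl)-4-[4-(2-tridecyl-1,3-dioxolan-2-yl)butyl]cyclohex-2-en-1-one F3. Syn-elimination of F3 towards C5 leads to dienone 12, which tautomerises, so the fallback comes back to the route at 13.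

Step 3. The aluminium hemiacetal may collapse before the quench, so that a second hydride transfer over-reduces the ester to the primary alcohol. The fallback replaces partial reduction by full reduction and re-oxidation, and it sets out from 5. LiAlH4 in THF at 0 °C should give 6-(2-tridecyl-1,3-dioxolan-2-yl)hexan-1-ol F4. Parikh–Doering oxidation of F4 (SO3·pyridine, DMSO, Et3N, CH2Cl2, 0 °C) should return the aldehyde, so the fallback comes back to the route at 6.

**Further compounds**

F1 | step 4 | 1-[(E)-6-(2-tridecyl-1,3-dioxolan-2-yl)hex-1-en-1-yl]pyrrolidine | C1CCN(C1)/C=C/CCCCC2(CCCCCCCCCCCCC)OCCO2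
F2 | step 5 | 6-(phenylselanyl)-4-[4-(2-tridecyl-1,3-dioxolan-2-yl)butyl]cyclohex-2-en-1-one (mixture of diastereomers) | O=C1C=CC(CCCCC2(CCCCCCCCCCCCC)OCCO2)CC1[Se]c3ccccc3
F3 | step 5 | 6-(benzeneseleninyl)-4-[4-(2-tridecyl-1,3-dioxolan-2-yl)butyl]cyclohex-2-en-1-one (mixture of diastereomers) | O=C1C=CC(CCCCC2(CCCCCCCCCCCCC)OCCO2)CC1[Se](=O)c3ccccc3
F4 | step 3 | 6-(2-tridecyl-1,3-dioxolan-2-yl)hexan-1-ol | OCCCCCCC1(CCCCCCCCCCCCC)OCCO1
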